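**Strategy**

The trimer is cut at both C4–C8 interflavan bonds into (+)-catechin (bottom unit), (+)-gallocatechin (top unit) and a middle flavan whose pyran ring C is built de novo around C4. As a ketone, C4 acidifies C3–H and activates the ortho carbon C8a of ring A. In one operation the potassium enolate of an α-benzyloxy 2-fluoroaryl ketone adds to 3,4-bis(benzyloxy)benzaldehyde (C2–C3 bond) and the aldolate oxygen displaces fluoride (O1–C8a bond), giving a protected dihydroflavonol. The same carbonyl keeps C2 and C3 mobile, so one dynamic asymmetric transfer hydrogenation sets both, and the C4 alcohol formed is the electrophile for the first interflavan bond.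

Key step: step 3

Remark: flavan numbering (O1, C2, C3, C4, C4a, C5–C8, C8a) is used for the middle unit; racemic 10 is written with the SMILES of its (2R,3R) enantiomer, aldolate 9 without stereodescriptors (equilibrating diastereomers), and 2-(benzyloxy)-N-methoxy-N-methylacetamide is taken as a commercial reagent.

**Route**

Step 1
Reactants: 1 1,3,5-trifluorobenzene; 2 2-(benzyloxy)-N-methoxy-N-methylacetamide
Product: 4 2-(benzyloxy)-1-(2,4,6-trifluorophenyl)ethan-1-one, via 2,4,6-trifluorophenyllithium 3 (not isolated)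
Conditions: n-BuLi, THF, −78 °C; then 2, −78 → −40 °C; aq NH4Cl
Reagents that add atoms: none
Why: Lithiation between two fluorines is regiochemically unambiguous and the aryllithium is stable at −78 °C, and the Weinreb ketone synthesis stops at the ketone because the chelated tetrahedral adduct survives until work-up.

Step 2
Reactants: 4 2-(benzyloxy)-1-(2,4,6-trifluorophenyl)ethan-1-one
Product: 6 2-(benzyloxy)-1-[2,4-bis(benzyloxy)-6-fluorophenyl]ethan-1-one, via para-monoether 5 (not isolated)
Conditions: BnOH (2.1 equiv), K2CO3, DMF, 0 → 50 °C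
Reagents that add atoms: benzyl alcohol, OCc1ccccc1
Why: Double SNAr on the ketone-activated ring should take the para fluorine first in the polar aprotic medium and then one ortho fluorine, after which two alkoxy donors conjugated with the carbonyl slow the third substitution and preserve the fluorine at the future C8a.

Step 3
Reactants: 6 2-(benzyloxy)-1-[2,4-bis(benzyloxy)-6-fluorophenyl]ethan-1-one; 7 3,4-bis(benzyloxy)benzaldehyde
Product: 10 rac-(2R*,3R*)-3,5,7-tris(benzyloxy)-2-[3,4-bis(benzyloxy)phenyl]chroman-4-one, via potassium enolate 8 (not isolated), via potassium aldolate 9 (not isolated)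
Conditions: KN(SiMe3)2 (1.0 equiv), THF, −78 °C; then 7, −78 → 40 °C; then DBU (0.1 equiv), rt
Reagents that add atoms: none
Why: Enolate 8 adds to aldehyde 7 (aldol addition, C2–C3), and the alkoxide of aldolate 9 attacks the fluorine-bearing carbon ortho to the carbonyl by addition–elimination (SNAr) through a Meisenheimer anion delocalised into the C4 carbonyl, expelling fluoride (O1–C8a). The closest known reaction types are base-mediated domino aldol/SNAr annulations of 2-fluoroaryl ketones and chromone or chromanone syntheses by intramolecular SNAr of an oxygen nucleophile. Ring C closes as a six-membered ring by attack of O1 on the sp2 carbon C8a (6-exo-trig counted on the C8a=C8 bond). The new stereocentres C2 and C3 arise as a racemate under thermodynamic control: the aldol is reversible (Curtin–Hammett), the chair-like closure and the DBU-mediated enolisation at C3 both favour the 2,3-trans isomer with aryl and benzyloxy groups equatorial, and the absolute configuration is deliberately left to step 4. The step needs O-arylation by the aldolate oxygen in a six-membered closure, which the substrate secures because the C3 oxygen is capped as a benzyl ether (no five-membered benzofuranone closure), only one fluorine is left, and neither enolate terminus can reach C8a. Loss of water to the α-benzyloxychalcone is held back by the aprotic medium and the use of exactly one equivalent of base.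

Step 4
Reactants: 10 rac-(2R*,3R*)-3,5,7-tris(benzyloxy)-2-[3,4-bis(benzyloxy)phenyl]chroman-4-one
Product: 11 (2R,3S,4R)-3,5,7-tris(benzyloxy)-2-[3,4-bis(benzyloxy)phenyl]chroman-4-ol
Conditions: RuCl[(S,S)-TsDPEN](p-cymene) (2 mol %), HCO2H (3 equiv), DBU (5 equiv), MeCN, 40 °C
Reagents that add atoms: none
Why: Noyori–Ikariya asymmetric transfer hydrogenation under dynamic kinetic resolution, in which DBU interconverts all stereoisomers of 10 by enolisation at C3 and by retro-oxa-Michael/oxa-Michael ring opening at C2, while the (S,S)-catalyst, which places the C4 hydroxyl on the α face and is matched with the 2α-aryl ketone (as in flavanone reductions to 2,4-cis flavan-4-ols), should consume only the (2R,3R)-trans ketone, so C2 and C3 are set by catalyst control and the C4 configuration, destroyed in step 6, is of no consequence.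

Step 5
Reactants: 12 (+)-catechin
Product: 13 (2R,3S)-5,7-bis(benzyloxy)-2-[3,4-bis(benzyloxy)phenyl]chroman-3-ol
Conditions: BnBr (4.4 equiv), K2CO3, DMF, 0 °C → rt
Reagents that add atoms: benzyl bromide, BrCc1ccccc1
Why: Williamson etherification of the four phenols with a base too weak to alkylate the secondary 3-OH or to epimerise C2.

Step 6
Reactants: 11 (2R,3S,4R)-3,5,7-tris(benzyloxy)-2-[3,4-bis(benzyloxy)phenyl]chroman-4-ol; 13 (2R,3S)-5,7-bis(benzyloxy)-2-[3,4-bis(benzyloxy)phenyl]chroman-3-ol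
Product: 14 3,5,7,3',4'-penta-O-benzylcatechin-(4α→8)-5,7,3',4'-tetra-O-benzylcatechin
Conditions: 13 (4 equiv), TMSOTf (0.2 equiv), 4 Å MS, CH2Cl2, −78 → −30 °C
Reagents that add atoms: none
Why: Friedel–Crafts alkylation in which Lewis-acid ionisation of the doubly activated benzylic C4–OH gives a cation that C8 of 13 (the most nucleophilic site of a 5,7-dialkoxyflavan) should attack anti to the C3 benzyloxy group, setting the 3,4-trans (4α) configuration, while the excess of 13 outruns self-condensation of 11.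

Step 7
Reactants: 15 (+)-gallocatechin
Product: 16 (2R,3S)-5,7-bis(benzyloxy)-2-[3,4,5-tris(benzyloxy)phenyl]chroman-3-ol
Conditions: BnBr (5.5 equiv), K2CO3, DMF, argon, 0 °C → rt
Reagents that add atoms: benzyl bromide, BrCc1ccccc1
Why: Williamson etherification of the five phenols as in step 5, run under argon because the pyrogallol ring is oxidation-prone until capped.

Step 8
Reactants: 16 (2R,3S)-5,7-bis(benzyloxy)-2-[3,4,5-tris(benzyloxy)phenyl]chroman-3-ol
Product: 17 (2R,3S,4S)-5,7-bis(benzyloxy)-4-(2-ethoxyethoxy)-2-[3,4,5-tris(benzyloxy)phenyl]chroman-3-ol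
Conditions: DDQ (2 equiv), 2-ethoxyethanol (5 equiv), CH2Cl2, rt
Reagents that add atoms: 2-ethoxyethanol, CCOCCO
Why: DDQ dehydrogenation of the electron-rich benzylic C4–H gives a stabilised cation that the alcohol traps on the face anti to the C2 aryl group, the standard way to turn a benzylated flavan-3-ol into a C4 electrophile without touching C2 or C3.

Step 9
Reactants: 14 3,5,7,3',4'-penta-O-benzylcatechin-(4α→8)-5,7,3',4'-tetra-O-benzylcatechin; 17 (2R,3S,4S)-5,7-bis(benzyloxy)-4-(2-ethoxyethoxy)-2-[3,4,5-tris(benzyloxy)phenyl]chroman-3-ol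
Product: 18 5,7,3',4',5'-penta-O-benzylgallocatechin-(4α→8)-3,5,7,3',4'-penta-O-benzylcatechin-(4α→8)-5,7,3',4'-tetra-O-benzylcatechin
Conditions: 14 (1.2 equiv), TMSOTf (0.5 equiv), CH2Cl2, −78 °C
Reagents that add atoms: none
Why: Friedel–Crafts alkylation as in step 6, in which the free C8 of the middle unit of 14 is the most nucleophilic position left (the bottom unit offers only C6) and attack anti to the C3 oxygen of the 2,3-trans cation should set the second 4α bond, the low temperature keeping the existing interflavan bond intact.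

Step 10
Reactants: 18 5,7,3',4',5'-penta-O-benzylgallocatechin-(4α→8)-3,5,7,3',4'-penta-O-benzylcatechin-(4α→8)-5,7,3',4'-tetra-O-benzylcatechin
Product: 19 gallocatechin-(4α→8)-catechin-(4α→8)-catechin (CNP0155646.1)
Conditions: H2 (1 atm), Pd(OH)2/C, THF/MeOH/H2O, rt
Reagents that add atoms: none
Why: Hydrogenolysis of all fourteen benzyl ethers under neutral conditions that leave the acid-labile interflavan bonds and the cyclic benzylic C2–O1 bonds untouched.

**Compound list**

1 | 1,3,5-trifluorobenzene | Fc1cc(F)cc(F)c1 | starting material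
2 | 2-(benzyloxy)-N-methoxy-N-methylacetamide | CON(C)C(=O)COCc1ccccc1 | starting material
3 | 2,4,6-trifluorophenyllithium | [Li]c1c(F)cc(F)cc1F | intermediate (not isolated)
4 | 2-(benzyloxy)-1-(2,4,6-trifluorophenyl)ethan-1-one | O=C(COCc1ccccc1)c1c(F)cc(F)cc1F | intermediate
5 | 2-(benzyloxy)-1-[4-(benzyloxy)-2,6-difluorophenyl]ethan-1-one | O=C(COCc1ccccc1)c1c(F)cc(OCc2ccccc2)cc1F | intermediate (not isolated)
6 | 2-(benzyloxy)-1-[2,4-bis(benzyloxy)-6-fluorophenyl]ethan-1-one | O=C(COCc1ccccc1)c1c(F)cc(OCc2ccccc2)cc1OCc1ccccc1 | intermediate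
7 | 3,4-bis(benzyloxy)benzaldehyde | O=Cc1ccc(OCc2ccccc2)c(OCc2ccccc2)c1 | starting material
8 | potassium (Z)-2-(benzyloxy)-1-[2,4-bis(benzyloxy)-6-fluorophenyl]ethen-1-olate | [K+].[O-]/C(=C\OCc1ccccc1)c1c(F)cc(OCc2ccccc2)cc1OCc1ccccc1 | intermediate (not isolated)
9 | potassium 1-[3,4-bis(benzyloxy)phenyl]-2-(benzyloxy)-3-[2,4-bis(benzyloxy)-6-fluorophenyl]-3-oxopropan-1-olate (equilibrating diastereomers) | [K+].[O-]C(c1ccc(OCc2ccccc2)c(OCc2ccccc2)c1)C(OCc1ccccc1)C(=O)c1c(F)cc(OCc2ccccc2)cc1OCc1ccccc1 | intermediate (not isolated)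
10 | rac-(2R*,3R*)-3,5,7-tris(benzyloxy)-2-[3,4-bis(benzyloxy)phenyl]chroman-4-one (2,3-trans; racemate) | c1ccccc1COc1cc(OCc3ccccc3)c2c(c1)O[C@H](c1ccc(OCc3ccccc3)c(OCc3ccccc3)c1)[C@@H](OCc1ccccc1)C2=O | intermediate
11 | (2R,3S,4R)-3,5,7-tris(benzyloxy)-2-[3,4-bis(benzyloxy)phenyl]chroman-4-ol (2,3-trans-3,4-trans) | c1ccccc1COc1cc(OCc3ccccc3)c2c(c1)O[C@H](c1ccc(OCc3ccccc3)c(OCc3ccccc3)c1)[C@@H](OCc1ccccc1)[C@@H]2O | intermediate
12 | (+)-catechin, (2R,3S) | Oc1cc(O)c2c(c1)O[C@H](c1ccc(O)c(O)c1)[C@@H](O)C2 | starting material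
13 | (2R,3S)-5,7-bis(benzyloxy)-2-[3,4-bis(benzyloxy)phenyl]chroman-3-ol | c1ccccc1COc1cc(OCc3ccccc3)c2c(c1)O[C@H](c1ccc(OCc3ccccc3)c(OCc3ccccc3)c1)[C@@H](O)C2 | intermediate
14 | 3,5,7,3',4'-penta-O-benzylcatechin-(4α→8)-5,7,3',4'-tetra-O-benzylcatechin | c1ccccc1COc1cc(OCc3ccccc3)c2c(c1)O[C@H](c1ccc(OCc3ccccc3)c(OCc3ccccc3)c1)[C@@H](OCc1ccccc1)[C@@H]2c1c(OCc3ccccc3)cc(OCc3ccccc3)c2c1O[C@H](c1ccc(OCc3ccccc3)c(OCc3ccccc3)c1)[C@@H](O)C2 | intermediate
15 | (+)-gallocatechin, (2R,3S) | Oc1cc(O)c2c(c1)O[C@H](c1cc(O)c(O)c(O)c1)[C@@H](O)C2 | starting material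
16 | (2R,3S)-5,7-bis(benzyloxy)-2-[3,4,5-tris(benzyloxy)phenyl]chroman-3-ol | c1ccccc1COc1cc(OCc3ccccc3)c2c(c1)O[C@H](c1cc(OCc3ccccc3)c(OCc3ccccc3)c(OCc3ccccc3)c1)[C@@H](O)C2 | intermediate
17 | (2R,3S,4S)-5,7-bis(benzyloxy)-4-(2-ethoxyethoxy)-2-[3,4,5-tris(benzyloxy)phenyl]chroman-3-ol | c1ccccc1COc1cc(OCc3ccccc3)c2c(c1)O[C@H](c1cc(OCc3ccccc3)c(OCc3ccccc3)c(OCc3ccccc3)c1)[C@@H](O)[C@H]2OCCOCC | intermediate
18 | 5,7,3',4',5'-penta-O-benzylgallocatechin-(4α→8)-3,5,7,3',4'-penta-O-benzylcatechin-(4α→8)-5,7,3',4'-tetra-O-benzylcatechin | c1ccccc1COc1cc(OCc3ccccc3)c2c(c1)O[C@H](c1cc(OCc3ccccc3)c(OCc3ccccc3)c(OCc3ccccc3)c1)[C@@H](O)[C@@H]2c1c(OCc3ccccc3)cc(OCc3ccccc3)c2c1O[C@H](c1ccc(OCc3ccccc3)c(OCc3ccccc3)c1)[C@@H](OCc1ccccc1)[C@@H]2c1c(OCc3ccccc3)cc(OCc3ccccc3)c2c1O[C@H](c1ccc(OCc3ccccc3)c(OCc3ccccc3)c1)[C@@H](O)C2 | intermediate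
19 | gallocatechin-(4α→8)-catechin-(4α→8)-catechin (CNP0155646.1) | Oc1cc(O)c2c(c1)O[C@H](c1cc(O)c(O)c(O)c1)[C@@H](O)[C@@H]2c1c(O)cc(O)c2c1O[C@H](c1ccc(O)c(O)c1)[C@@H](O)[C@@H]2c1c(O)cc(O)c2c1O[C@H](c1ccc(O)c(O)c1)[C@@H](O)C2 | target

**Step count and risks**

Total step count: 10. Longest linear sequence: 7 steps (steps 1, 2, 3, 4, 6, 9, 10, from 1 to 19).

Steps most likely to fail:

1. Step 4. Ring-opening racemisation at C2 may be slower than hydride transfer, so that the reduction stalls as a kinetic resolution. The catalyst may also select a minor 2,3-cis ketone, or reduce the electron-rich carbonyl only sluggishly. Fallback (resolution with recycling instead of in-flask deracemisation), setting out from 10 and coming back at 11: the reduction is run without amine base (RuCl[(S,S)-TsDPEN](p-cymene), HCO2Na, H2O/EtOAc, rt) to about half conversion. Alcohol 11 is separated from the unreacted (2S,3S)-enantiomer of the ketone F2. F2 is returned to racemic 10 in a separate flask by DBU in MeCN and resubmitted.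

2. Step 3. Retro-aldol cleavage and β-elimination of the aldolate to the α-benzyloxychalcone may outrun the SNAr closure, and the enolate may attack the fluoroarene of a second molecule. Fallback (Lewis-acid C–C bond formation with the alkoxide masked, then a separate closure), setting out from 6 and coming back at 10: one-pot enol silane formation and Mukaiyama aldol addition of 6 to 7 (TMSOTf, i-Pr2NEt, CH2Cl2, −78 °C) should give the β-trimethylsilyloxy ketone F1. CsF in DMF then releases the alkoxide and closes ring C by SNAr to give 10.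

3. Step 9. The cation from 17 may be consumed by self-condensation through its own free C8. Attack at the C6 positions of 14, acid-induced cleavage of the interflavan bond already present and incomplete facial control at C4 are further risks. Fallback (C8-capped electrophile), setting out from 16 and coming back at 19: NBS in CH2Cl2 at low temperature should brominate C8 to give 8-bromo-penta-O-benzylgallocatechin F3. DDQ and 2-ethoxyethanol convert it into the 8-bromo-4-(2-ethoxyethoxy) electrophile F4, which can be used in excess with 14 and TMSOTf to give the 8-bromo protected trimer F5. Hydrogenolysis (H2, Pd(OH)2/C, Et3N, THF/MeOH/H2O) removes bromine and all benzyl groups to give 19.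

**Further compounds**

F1 | step 3 | 1-[3,4-bis(benzyloxy)phenyl]-2-(benzyloxy)-3-[2,4-bis(benzyloxy)-6-fluorophenyl]-1-(trimethylsilyloxy)propan-3-one (diastereomer mixture) | C[Si](C)(C)OC(c1ccc(OCc2ccccc2)c(OCc2ccccc2)c1)C(OCc1ccccc1)C(=O)c1c(F)cc(OCc2ccccc2)cc1OCc1ccccc1
F2 | step 4 | (2S,3S)-3,5,7-tris(benzyloxy)-2-[3,4-bis(benzyloxy)phenyl]chroman-4-one | c1ccccc1COc1cc(OCc3ccccc3)c2c(c1)O[C@@H](c1ccc(OCc3ccccc3)c(OCc3ccccc3)c1)[C@H](OCc1ccccc1)C2=O
F3 | step 9 | (2R,3S)-5,7-bis(benzyloxy)-8-bromo-2-[3,4,5-tris(benzyloxy)phenyl]chroman-3-ol | c1ccccc1COc1cc(OCc3ccccc3)c2c(c1Br)O[C@H](c1cc(OCc3ccccc3)c(OCc3ccccc3)c(OCc3ccccc3)c1)[C@@H](O)C2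
F4 | step 9 | (2R,3S,4S)-5,7-bis(benzyloxy)-8-bromo-4-(2-ethoxyethoxy)-2-[3,4,5-tris(benzyloxy)phenyl]chroman-3-ol | c1ccccc1COc1cc(OCc3ccccc3)c2c(c1Br)O[C@H](c1cc(OCc3ccccc3)c(OCc3ccccc3)c(OCc3ccccc3)c1)[C@@H](O)[C@H]2OCCOCC
F5 | step 9 | 8-bromo-5,7,3',4',5'-penta-O-benzylgallocatechin-(4α→8)-3,5,7,3',4'-penta-O-benzylcatechin-(4α→8)-5,7,3',4'-tetra-O-benzylcatechin | c1ccccc1COc1cc(OCc3ccccc3)c2c(c1Br)O[C@H](c1cc(OCc3ccccc3)c(OCc3ccccc3)c(OCc3ccccc3)c1)[C@@H](O)[C@@H]2c1c(OCc3ccccc3)cc(OCc3ccccc3)c2c1O[C@H](c1ccc(OCc3ccccc3)c(OCc3ccccc3)c1)[C@@H](OCc1ccccc1)[C@@H]2c1c(OCc3ccccc3)cc(OCc3ccccc3)c2c1O[C@H](c1ccc(OCc3ccccc3)c(OCc3ccccc3)c1)[C@@H](O)C2
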